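The runs are simulated with constants of no real substance, noise included.

1. We must choose which X charge to take to 12 h if we want the most Q in the flask at the end. Two earlier runs guide the choice.

| flask | G | D | X | remark | time |
|---|---|---|---|---|---|
| grey | 0.30 M | 0.54 M | 24 mM | run made earlier |  |
| ochre | 0.30 M | 0.54 M | 280 mM | run made earlier |  |
| Monday's | 0.30 M | 0.540 M | 20 mM |  | 12 h |
| Friday's | 0.30 M | 0.540 M | 60 mM |  | 12 h |
| Saturday's | 0.30 M | 0.540 M | 200 mM |  | 12 h |

- grey (time / h: Q / %): 0.500: 10.3; 0.833: 18.7; 1.33: 29.2; 2.00: 34.8; 4.00: 36.2; 6.00: 31.2
- ochre (time / h: Q / %): 1.00: 29.1; 2.00: 18.1; 3.00: 14.4; 4.00: 13.7; 5.00: 13.8; 6.00: 11.8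

(scatter of a reading: 1 percentage point)

- amount of Q at the end, in percent of the G charged for Monday's, Friday's, Saturday's, in this order
- how the row runs (rises, then falls / hardly changes / falls all the way / falls, then rises / rises all the way)

- a reading or a percentage of Q counts all its forms, free or not
- "hardly changes" means that all values lie within two and a half points (for a concentration: within two and a half percent of the largest)

2. The flasks share their G and D charges. If every step ran at a rate proportional to X, their readings would lie on one curve against X times time, which is Selwyn's test. We therefore carry the ochre-equivalent time τ, a flask's time multiplied by its X charge and divided by the ochre charge. At the end τ is 0.857 h for Monday's, 2.57 h for Friday's and 8.57 h for Saturday's.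

3. The grey run gives a weak test. Its last reading, 31.2%, stands at τ = 0.514 h, a little above the ochre run's first reading, 29.1% at 1.00 h, as one falling curve allows.

4. Our own reckoning reads the ochre run at these times. Monday's τ comes earlier than the first ochre reading, so we take about 29.1%. Friday's lies between two readings and interpolates to 16.0%. Saturday's comes later than the last reading, so we take that reading, 11.8%. Our row falls at each step, and Monday's stands higher than the other two, so we would charge 20 mM.

5. The forecast gives 20%, 26% and 13%, a row that rises, then falls, on the ground that “yield is capped by X charged, not by time”. Its highest value stands at Friday's, and ours at Monday's.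

6. The flasks give 19.5%, 10.2% and 9.58%: the row falls all the way. The steps behind them are these:

    D + X + Q → X + J (k = 0.0110 L² mol⁻² s⁻¹)
    D + X + E → X + Q (k = 0.0130 L² mol⁻² s⁻¹)
    E → Z (k = 2.70 × 10⁻⁵ s⁻¹)
    D + Q ⇌ L, settled at all times (K = 0.620 L mol⁻¹)
    G + X → X + E (k = 0.0270 L mol⁻¹ s⁻¹)

Monday's holds more Z than Saturday's at 12.0 h, 22.6% against 5.03%. Monday's at 120 h has τ = 8.57 h, the same as Saturday's at its end, 8.57 h. Yet Saturday's holds 9.58% of Q at 12.0 h, and Monday's holds 0.0153% at 120 h.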